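**Retrosynthetic overview**

- The target chromanone is opened at the O1–C2 bond: a 6-endo oxa-Michael closure of the open-chain 2-hydroxyaryl enone (E)-7-hydroxycymopolone, the presumed biogenetic precursor. This is the last step and sets the only stereocentre under catalyst control.
- (E)-7-Hydroxycymopolone is cut at the aryl–acyl bond: photochemical acylation of 2-bromo-1,4-benzoquinone by (2E)-7-hydroxy-3,7-dimethyloct-2-enal, with no protecting groups.
- The enal comes from geraniol (selective hydration of the remote alkene, then allylic oxidation); the quinone comes from bromohydroquinone.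
- Ring order: the arene is bought; the pyranone ring is the only ring made, in the final step.

The thiourea pseudoenantiomer that leads to the (R)-chromanone in step 5 is assigned by a pilot run.

**Route**

Step 1
Reactants: 1 geraniol, (2E)-3,7-dimethylocta-2,6-dien-1-ol
Product: 3 (2E)-3,7-dimethyloct-2-ene-1,7-diol, via organomercurial acetate 2 (not isolated)
Conditions: Hg(OAc)2 (1.0 equiv), THF/H2O (1:1), 20 °C; then NaBH4, 0 °C
Reagents that add atoms: water, O
Why: Markovnikov oxymercuration–demercuration, in which Hg(OAc)2 takes the electron-richer remote 6,7-alkene in preference to the inductively deactivated allylic-alcohol alkene, water opens the mercurinium ion at the tertiary carbon and NaBH4 replaces mercury by hydrogen, leaving the 2E geometry untouched and no stereocentre behind.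

Step 2
Reactants: 3 (2E)-3,7-dimethyloct-2-ene-1,7-diol
Product: 4 (2E)-7-hydroxy-3,7-dimethyloct-2-enal
Conditions: TEMPO (2,2,6,6-tetramethylpiperidin-1-oxyl, 10 mol%), PhI(OAc)2 (1.1 equiv), CH2Cl2, 20 °C
Reagents that add atoms: none
Why: Oxoammonium (TEMPO/PhI(OAc)2) oxidation is selective for the primary allylic alcohol, cannot touch the tertiary alcohol and does not isomerise the E-alkene.

Step 3
Reactants: 5 bromohydroquinone, 2-bromobenzene-1,4-diol
Product: 6 2-bromo-1,4-benzoquinone
Conditions: NaIO4 (1.1 equiv), CH2Cl2/H2O, 20 °C
Reagents that add atoms: none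
Why: Periodate oxidation of a hydroquinone to its p-quinone is a fast, clean two-electron oxidation.

Step 4
Reactants: 4 (2E)-7-hydroxy-3,7-dimethyloct-2-enal; 6 2-bromo-1,4-benzoquinone
Product: 7 (E)-7-hydroxycymopolone, (2E)-1-(4-bromo-2,5-dihydroxyphenyl)-7-hydroxy-3,7-dimethyloct-2-en-1-one
Conditions: hν (450 nm LEDs), PhCF3, N2, 20 °C, enal in threefold excess over the quinone (surplus enal recovered unchanged); chromatography on silica without base
Reagents that add atoms: none
Why: Photo-Friedel–Crafts acylation of a quinone by an aldehyde, a 1:1 addition in which the visible-light-excited triplet of 6 abstracts the formyl hydrogen of 4, the nucleophilic acyl radical bonds to ring carbon C5 (β to the C1 carbonyl, which bromine does not deactivate by lone-pair donation, and remote from bromine) and tautomerisation gives the acylhydroquinone with every atom of both partners retained and nothing split off; the E-alkene survives because the enal does not absorb at 450 nm and 4 has no electron-rich alkene left for oxetane formation.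

Step 5
Reactants: 7 (E)-7-hydroxycymopolone
Product: 8 (2R)-7-bromo-6-hydroxy-2-(4-hydroxy-4-methylpentyl)-2-methyl-2,3-dihydro-4H-chromen-4-one
Conditions: 1-[3,5-bis(trifluoromethyl)phenyl]-3-(6'-methoxycinchonan-9-yl)thiourea (9-epi, quinine- or quinidine-derived, 10–20 mol%, the pseudoenantiomer that gives (R)-8), PhMe/CH2Cl2 (4:1), 0 °C
Reagents that add atoms: none
Why: Proposed new method: a catalytic enantioselective 6-endo-trig intramolecular oxa-Michael addition onto an unactivated β,β-dialkyl enone, in which the quinuclidine nitrogen deprotonates the chelated 2-hydroxyl (the only nucleophile both acidic enough and within reach, since an amine does not ionise the tertiary alcohol) while the thiourea N–H pair binds the enone oxygen, so the phenoxide is delivered to one enantiotopic face of the geometrically pure E-alkene and C2 is set as R under catalyst control; the closure itself is the isomerisation that simple bases effect readily on 2-hydroxyaryl prenyl-type ketones, and the closest known reaction types are the cinchona-thiourea-catalysed asymmetric oxa-Michael cyclisation of 2-hydroxyphenyl alkylidene β-ketoesters to chromanones and flavanones and the amine-catalysed oxa-Michael closures that set the 2-methyl-2-alkyl chromane centre in tocopherol syntheses.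

**Compound list**

1 | geraniol, (2E)-3,7-dimethylocta-2,6-dien-1-ol | CC(C)=CCC/C(C)=C/CO | starting material
2 | acetoxy[(6E)-2,8-dihydroxy-2,6-dimethyloct-6-en-3-yl]mercury, racemic at the mercury-bearing carbon, not isolated | CC(C)(O)C([Hg]OC(C)=O)CC/C(C)=C/CO | intermediate
3 | (2E)-3,7-dimethyloct-2-ene-1,7-diol | CC(C)(O)CCC/C(C)=C/CO | intermediate
4 | (2E)-7-hydroxy-3,7-dimethyloct-2-enal | CC(C)(O)CCC/C(C)=C/C=O | intermediate
5 | bromohydroquinone, 2-bromobenzene-1,4-diol | Oc1ccc(O)c(Br)c1 | starting material
6 | 2-bromo-1,4-benzoquinone, 2-bromocyclohexa-2,5-diene-1,4-dione | O=C1C=CC(=O)C(Br)=C1 | intermediate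
7 | (E)-7-hydroxycymopolone, (2E)-1-(4-bromo-2,5-dihydroxyphenyl)-7-hydroxy-3,7-dimethyloct-2-en-1-one | CC(C)(O)CCC/C(C)=C/C(=O)c1cc(O)c(Br)cc1O | intermediate
8 | (2R)-7-bromo-6-hydroxy-2-(4-hydroxy-4-methylpentyl)-2-methyl-2,3-dihydro-4H-chromen-4-one | CC(C)(O)CCC[C@]1(C)CC(=O)c2cc(O)c(Br)cc2O1 | target

**Step count**

Total steps: 5. Longest linear sequence: 4 (steps 1, 2, 4, 5 from geraniol).

**Steps most likely to fail**

1. Step 5 (most likely). The enone is unactivated and β,β-dialkyl, so the catalysed closure may be slow, and any uncatalysed closure or base-induced ring opening and re-closure of 8 lowers the ee. Compound 7 must enter the step free of racemic chromanone. Fallback, setting out from 7 and coming back at 8: close the ring without a chiral catalyst (K2CO3, MeOH, 20 °C) and separate the racemate on a chiral stationary phase (preparative SFC) into 8 and (2S)-7-bromo-6-hydroxy-2-(4-hydroxy-4-methylpentyl)-2-methyl-2,3-dihydro-4H-chromen-4-one F1. F1 is returned to the racemate by heating with DBU (ring opening to 7 and re-closure) and separated again.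

2. Step 4. The position of acylation on the bromoquinone (C5 wanted, C6 or C3 possible) is predicted rather than established. The triplet quinone may also attack allylic hydrogens or isomerise the enone. Fallback, setting out from 4 and coming back at 7: commercial 2,5-dibromohydroquinone is protected (MOMCl, i-Pr2NEt, CH2Cl2) as 1,4-dibromo-2,5-bis(methoxymethoxy)benzene F2. One bromine–lithium exchange (n-BuLi, THF, −78 °C) gives [4-bromo-2,5-bis(methoxymethoxy)phenyl]lithium F3. Two equivalents of F3 are used, the first being consumed by the tertiary hydroxyl, and addition to aldehyde 4 gives (2E)-1-[4-bromo-2,5-bis(methoxymethoxy)phenyl]-3,7-dimethyloct-2-ene-1,7-diol F4 (racemic at C1). MnO2 (CH2Cl2, 20 °C) oxidises the benzylic-allylic alcohol to (2E)-1-[4-bromo-2,5-bis(methoxymethoxy)phenyl]-7-hydroxy-3,7-dimethyloct-2-en-1-one F5. Brief HCl in MeOH/THF at 20 °C removes both MOM groups to give 7, which is chromatographed free of any cyclised material.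

3. Step 1. Selectivity between the two trisubstituted alkenes of geraniol may be incomplete, and some mercury-induced cyclisation is possible. Fallback, setting out from 1 and coming back at 3: acetylation (Ac2O, pyridine) gives geranyl acetate F6. mCPBA (CH2Cl2, 0 °C) epoxidises the electron-richer remote alkene to (2E)-6,7-epoxy-3,7-dimethyloct-2-en-1-yl acetate F7 (racemic). LiAlH4 (THF, 0 °C) opens the epoxide at the secondary carbon and cleaves the acetate, returning diol 3.

**Further compounds**

F1 | step 5 | (2S)-7-bromo-6-hydroxy-2-(4-hydroxy-4-methylpentyl)-2-methyl-2,3-dihydro-4H-chromen-4-one | CC(C)(O)CCC[C@@]1(C)CC(=O)c2cc(O)c(Br)cc2O1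
F2 | step 4 | 1,4-dibromo-2,5-bis(methoxymethoxy)benzene | COCOc1cc(Br)c(OCOC)cc1Br
F3 | step 4 | [4-bromo-2,5-bis(methoxymethoxy)phenyl]lithium | [Li]c1cc(OCOC)c(Br)cc1OCOC
F4 | step 4 | (2E)-1-[4-bromo-2,5-bis(methoxymethoxy)phenyl]-3,7-dimethyloct-2-ene-1,7-diol, racemic at C1 | CC(C)(O)CCC/C(C)=C/C(O)c1cc(OCOC)c(Br)cc1OCOC
F5 | step 4 | (2E)-1-[4-bromo-2,5-bis(methoxymethoxy)phenyl]-7-hydroxy-3,7-dimethyloct-2-en-1-one | CC(C)(O)CCC/C(C)=C/C(=O)c1cc(OCOC)c(Br)cc1OCOC
F6 | step 1 | geranyl acetate, (2E)-3,7-dimethylocta-2,6-dien-1-yl acetate | CC(C)=CCC/C(C)=C/COC(C)=O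
F7 | step 1 | (2E)-6,7-epoxy-3,7-dimethyloct-2-en-1-yl acetate, racemic | CC1(C)OC1CC/C(C)=C/COC(C)=O
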